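The numbers in the tables were generated by integration with constants of no real substance; the scatter is artificial.

Flask eta cannot end level with flask zeta unless zeta's mean rate of making E is 3.33 times eta's, since E at the end is mean rate times time. I called this number the break-even ratio: the time of eta divided by the time of zeta. For the opposite outcome, the temperature gap of 40.0 K would have to raise the mean rate by less than that.

| setting | Thursday's | Saturday's | Friday's | zeta | eta |
|---|---|---|---|---|---|
| X | 0.025 M | 0.10 M | 0.050 M | 0.050 M | 0.050 M |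
| Z | 0.030 M | 0.030 M | 0.015 M | 0.0300 M | 0.0300 M |
| Q | 3.8 mM (held) | 3.8 mM (held) | 3.8 mM (held) | 3.8 mM (held) | 3.8 mM (held) |
| temperature | −20 °C | 5 °C | −20 °C | 25 °C | −15 °C |
| remark | run made earlier | run made earlier | run made earlier |  |  |
| time |  |  |  | 30 min | 100 min |

| run | time / min | E / % | D / % |
|---|---|---|---|
| Thursday's | 12.0 | 1.3 | 0 |
| Thursday's | 20.0 | 0.7 | 0 |
| Thursday's | 30.0 | 1.4 | 0 |
| Thursday's | 50.0 | 3.6 | 0.2 |
| Thursday's | 80.0 | 5.8 | 0 |
| Thursday's | 120 | 8.1 | 0.5 |
| Thursday's | 180 | 12.3 | 0.6 |
| Saturday's | 2.50 | 0 | 0 |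
| Saturday's | 8.00 | 3.3 | 0 |
| Saturday's | 15.0 | 5.7 | 0.4 |
| Saturday's | 20.0 | 9.0 | 0.6 |
| Saturday's | 25.0 | 10.7 | 0.6 |
| Saturday's | 40.0 | 16.9 | 1.1 |
| Saturday's | 50.0 | 20.3 | 1.7 |
| Friday's | 12.0 | 0.3 | 0.3 |
| Friday's | 25.0 | 1.2 | 0 |
| Friday's | 50.0 | 4.8 | 0.1 |
| Friday's | 90.0 | 6.8 | 0 |
| Friday's | 180 | 12.2 | 0.2 |

(each reading ± 0.5 percentage points)

1. the flask that ends with the higher amount of E, in percent of the X charged, or "neither" when 2 percentage points or less lies between them (zeta / eta / neither)
2. final E, as a percentage of the X charged, in zeta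
3. final E, as a percentage of the X charged, in eta

- at the start none of Q is in solution

I read each mean rate as the last E reading over its time, a share of the X charge per hour. Thursday's run gave 0.0410 /h. Friday's run, with twice the X and half the Z, two changes at once, gave 0.0407 /h, and I took this rate (a pseudo-first-order constant) as free of the charges. Saturday's run gave 0.244 /h. I carried the same factor per degree from these readings to both flasks:

zeta, straight line: 1.01 /h

eta, straight line: 0.0586 /h

Drawn straight, zeta would turn 50.7 % of its X into E, but X falls as it goes. So I replaced the curve by its mean, taking the mean X in each flask as the charge less half of that flask's own straight-line share: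

zeta, mean rate: 0.757 /h, so E is 37.8 %

eta, straight share 9.76 %, mean rate: 0.0557 /h, so E is 9.28 %

ratio of the mean rates: 13.6

This stands well above break-even, so I committed to zeta.

The forecast said zeta, with 38 % for zeta and 10 % for eta, on the ground: “I therefore take first order in X, zero order in Z, at fixed Q.”

Flask zeta gave 29.2 % and flask eta 10.8 %, so zeta ended higher.

    X + L → E (k = 0.210 /M/s, Ea = 56.0 kJ/mol)
    Z + E ⇌ D (K = 1300 /M, k = 0.0180 /M/s, Ea = 55.0 kJ/mol, ΔH = −16.0 kJ/mol)
    X + Z → J (k = 0.0210 /M/s, Ea = 43.0 kJ/mol)
    Q ⇌ L, rate k4*(csat - [L]) (kL = 0.00590 /s)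
    (constants at 25 °C)

In zeta, J stood at 37.1 % at the end, more than E. The ratio of mean rates came to 9.00 against the break-even 3.33. Eta repeated at 0 °C, for the same time, gave 27.6 %. Zeta's mean rate was 3.53 times that flask's, close to break-even, and the two ended 1.6 percentage points apart.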